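If a charge has to dissolve before it can react, the reagent charged in the smaller amount need not be what stops the links.

solid first end groups 0.20 M; second end groups 0.180 M; time 30 s

    first end groups + second end groups ⇌ links + by-product (K1 = 1.19, k1 = 0.834 M⁻¹ s⁻¹)
    solid first end groups ⇌ first end groups, rate k2*(cs2 - [first end groups]) while solid is left; crystals form when [first end groups] > cs2 (cs2 = 0.12 M, k2 = 0.0236 s⁻¹)
    links ⇌ isomer of the product (K3 = 0.72, k3 = 0.149 s⁻¹)

- given per volume of solution although it is solid: solid first end groups
- at the start none of the solid first end groups is in solution
- first end groups means what is dissolved; the solid is not counted in it
- run time (flask): 30 s

- links at 30 s, in percent of the solid first end groups charged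
- concentration of first end groups in solution at 15 s, in percent of saturation
- the change that raises the amount of links at 30 s, in percent of the solid first end groups charged most ("none" if none brings more than 2 percentage points) (amber / blue / grey / none)
- amount of links at 30 s, in percent of the solid first end groups charged, after amber

- amber: doubling the solubility in step 2, all else as stated
- blue: doubling the dissolution coefficient of step 2, all else as stated
- grey: doubling the amount of second end groups, all else as stated

We count in fractions of the solid charged. Each link or isomer spends one second end group, the limiting reagent of this flask, so links stay within 90.0%. But that balance contains no time. Dissolution into an empty solution gives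

dissolution coefficient × solubility × time / charge = 0.0236 s⁻¹ × 0.12 M × 30 s / 0.20 M = 42.5%

This fraction, the most that step 2 can deliver by that time, is the supply ceiling. It is lower than the first limit, so dissolution looks like the rate-limiting step.

The objection is that the solution does not stay empty. Setting dissolution equal to capture at the charged second end groups gives the filling of the solution:

fill = k2 / (k2 + k1 × second end groups) = 13.6% of saturation

Delivery is then 36.7%, of which 8.15% stays dissolved. Links and isomer relax in 1.95 s, short against the run, so we split the remainder by step 3:

links = (delivered − dissolved) / (1 + K3) = 16.6%

The next objection is the way back of step 1. On these estimated amounts it comes to 79.6% of the forward rate at the end, so we take our figure for links as high and commit to a little under it. We keep the fill for the earlier reading.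

The same two formulas rank the changes by delivery: amber 73.4%, blue 64.6%, grey 39.4%. We choose amber, but with the way back in the reckoning we do not simply double its links.

The forecast puts links at 15.2%, and at 25.4% after amber. It puts first end groups at 13.8% of saturation. Its ground is that "Dissolution is the slow step". Its links lie below our figure.

The flask gives 15.3% of links, and 25.4% after amber, whose gain is 10 percentage points. Its first end groups stand at 13.8% of saturation at 15.0 s. At 30.0 s the flask still has 63.1% of its charge as solid and 73% of its second end groups, so it has drawn 86.8% of its ceiling. In a neighbouring flask with 0.80 M of solid, all else held, the ceiling falls to 10.6% of its charge, and that flask holds 3.83% of links.

(Its constants were drawn at random within sensible limits; what happens was integrated by code.)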